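Slowness is what to watch in these flasks: the eta run ends at a crawl, and the question is what that crawl says about a flask charged with target.

| setting | eta | theta | gamma | zeta | alpha |
|---|---|---|---|---|---|
| starting material | 0.200 M | 0.100 M | 0.200 M | 0.400 M | 0.200 M |
| partner | 0.600 M | 0.500 M | 0.900 M | 0.600 M | 0.600 M |
| target |  |  |  |  | 0.200 M |
| time |  |  |  |  | 22 min |

- eta run (time / min: [target] / M): 0.88: 0.0066; 2.0: 0.0134; 4.4: 0.0260; 9.8: 0.0441; 22: 0.0610
- theta run (time / min: [target] / M): 0.88: 0.0026; 2.0: 0.0048; 4.4: 0.0113; 9.8: 0.0205; 22: 0.0302
- gamma run (time / min: [target] / M): 0.88: 0.0109; 2.0: 0.0242; 4.4: 0.0430; 9.8: 0.0669; 22: 0.0754
- zeta run (time / min: [target] / M): 0.88: 0.0129; 2.0: 0.0244; 4.4: 0.0464; 9.8: 0.0752; 22: 0.0968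

(each reading ± 6 × 10⁻⁴ M)

- Overall: starting material + partner -> target.
- Constant volume, constant temperature.
- "The second partner" is partner.
- An order is taken over about fifteen percent of the charge, up and down.
- A share of target counts the target that was charged too.

1. order of the initial rate in [starting material], near the charge of the eta run, the rate being that where two percent of its starting material are target (one fixed amount of target, the same in the runs compared)
2. order of the initial rate in [partner], near the charge of the eta run, the rate being that where two percent of its starting material are target
3. target in the alpha run at 22 min, as a share of the starting material charged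

**How slow is it?** In the eta run, target forms at 0.00670 M min⁻¹ on average over the first 2.0 min. Between the last two readings it forms at 0.00139 M min⁻¹, at a mean c(target) of 0.0525 M.

**What rate did you expect there?** The first two readings of each run, summed, give orders of 0.899 in starting material (zeta against eta) and 1.39 in partner (gamma against eta), read across those wider steps. Setting aside the fall of partner, the pseudo-first-order picture scales the early rate by the starting material not yet turned into target. That gives 0.00494 M min⁻¹. The reading is lower, so 0.00355 M min⁻¹ is missing.

**Missing from which side?** Partly from the starting material, I judge. Doubling the charge of starting material, zeta against eta, raises c(target) at 0.88 min by a factor of 1.95, but at 22 min by a factor of 1.59. I do not split the gap here, and reckon the two extremes instead.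

**Then suppose the whole gap is loss of target. What follows?** Each unit of target then leaves at 0.0676 min⁻¹. Dividing the early rate by this gives the balance level, the c(target) at which rate in equals rate out, and time has dropped out: 0.0991 M. The alpha run is charged with 0.200 M, above this level. With the rate in held at its early value, c(target) falls to 0.122 M at 22 min, or 60.9% of the starting material.

**And if target is inert?** The alpha run adds the gain of the eta run to its charge, which gives 130%. I hold the gap to be shared between the two sides, so I commit to the middle, 95.7%, which is below the charge.

The forecast says 1 in starting material, 1.5 in partner and 111%, holding that added “target should cut the rate about fivefold”. Its share stands above mine and above the charge.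

    starting material + partner → target (0.03570 M⁻¹ min⁻¹)
    starting material + 2 partner → target + partner (0.04494 M⁻² min⁻¹)
    2 starting material → homo dimer (0.09960 M⁻¹ min⁻¹)
    target + partner → side product (0.04086 M⁻¹ min⁻¹)

The flask gives orders of 1.0 and 1.5 and a share of 92.5%, so c(target) in the alpha run is 0.185 M at 22 min, below the 0.200 M charged. A fit in which the starting material is lost by itself forecast 126% for the alpha run, higher. The alpha run ended at 1.87 times the balance level, and its share stands 54.3% of the way down from the inert mark to the mark of pure target loss.

The earlier runs and the new flask were generated by integration from invented constants.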